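The route rests on cutting ring C of the flavan unit at O1–C2 and C3–C4. The feature exploited is that O1 and C4 hang on the adjacent ring A carbons C8a and C4a, so an ortho-quinone methide across C4a/C8a is the four-atom partner, while trans ring B (C2) and galloyloxy (C3) map onto an (E)-enol gallate. One (4+2) cycloaddition therefore closes ring C, forms both bonds and both stereocentres and brings in the second gallate. Its precursor is the ring A ortho-hydroxybenzyl alcohol that already carries the galloylated chalcan unit at C8, with its three nucleophilic aryl CH positions capped by bromine that is lost in the final hydrogenolysis.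

Key step: step 15

Locants: flavan numbering for the lower unit (O1, C2, C3, C4, C4a, C5–C8, C8a; rings A, B, C); in the chalcan unit Ca is the diarylmethine carbon bonded to C8, Cb the carbinol carbon, ring A′ the 2,4,6-trioxygenated ring and ring B′ the 3,4,5-trioxygenated ring; Bn = benzyl, MOM = methoxymethyl, Bpin = pinacolboryl.

Assumption: 1,3,5-tris(benzyloxy)benzene, 3,4,5-tris(benzyloxy)benzaldehyde and 3,4,5-tris(benzyloxy)benzoic acid are treated as catalogue compounds; each is otherwise reached in one or two routine steps from phloroglucinol or gallic acid.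

Step 1
Reactants: 1 2,4,6-trihydroxybenzaldehyde
Product: 2 4,6-bis(benzyloxy)-2-hydroxybenzaldehyde
Conditions: BnBr (2.05 equiv), K2CO3 (2.2 equiv), DMF, 0 °C → rt
Reagents that add atoms: benzyl bromide, BrCc1ccccc1
Why: Williamson ether synthesis in which the 4-OH and one ortho-OH are alkylated, while the remaining ortho-OH is held in the hydrogen bond to the formyl oxygen and should stay free when benzyl bromide is limited to two equivalents.

Step 2
Reactants: 2 4,6-bis(benzyloxy)-2-hydroxybenzaldehyde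
Product: 3 2,4-bis(benzyloxy)-6-(methoxymethoxy)benzaldehyde
Conditions: NaH (1.2 equiv), MOMCl (1.3 equiv), DMF, 0 °C → rt
Reagents that add atoms: chloromethyl methyl ether, COCCl
Why: Williamson-type O-alkylation of the sodium phenoxide gives the MOM acetal, which masks O8a through the ylide, alkoxide and acylation steps and can later be removed without touching benzyl ethers or esters.

Step 3
Reactants: 4 1,3,5-tris(benzyloxy)benzene
Product: 7 2-[2,4,6-tris(benzyloxy)phenyl]ethyl methanesulfonate, via aryllithium 5 (not isolated), via lithium alkoxide 6 (not isolated)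
Conditions: n-BuLi (1.05 equiv), THF, 0 °C; oxirane (3 equiv), 0 °C → rt; MsCl (1.3 equiv), 0 °C
Reagents that add atoms: oxirane, C1CO1; methanesulfonyl chloride, CS(=O)(=O)Cl
Why: Directed ortho-lithiation between two benzyloxy groups (the three ring CH are equivalent, so a single aryllithium forms), SN2 opening of oxirane and in-flask sulfonylation of the alkoxide should give the primary mesylate.

Step 4
Reactants: 7 2-[2,4,6-tris(benzyloxy)phenyl]ethyl methanesulfonate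
Product: 9 {2-[2,4,6-tris(benzyloxy)phenyl]ethyl}triphenylphosphonium iodide, via primary iodide 8 (not isolated)
Conditions: NaI (1.5 equiv), PPh3 (1.5 equiv), MeCN, reflux
Reagents that add atoms: sodium iodide, [Na+].[I-]; triphenylphosphine, c1ccc(cc1)P(c1ccccc1)c1ccccc1
Why: Finkelstein exchange to the primary iodide followed by SN2 quaternisation of triphenylphosphine; sodium methanesulfonate precipitates and the salt is purified by trituration.

Step 5
Reactants: 9 {2-[2,4,6-tris(benzyloxy)phenyl]ethyl}triphenylphosphonium iodide; 3 2,4-bis(benzyloxy)-6-(methoxymethoxy)benzaldehyde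
Product: 11 (Z)-1-[2,4-bis(benzyloxy)-6-(methoxymethoxy)phenyl]-3-[2,4,6-tris(benzyloxy)phenyl]prop-1-ene, via phosphonium ylide 10 (not isolated)
Conditions: NaN(SiMe3)2 (1.15 equiv), 9 (1.2 equiv), THF, −78 → 0 °C; then 3, −78 °C → rt
Reagents that add atoms: none
Why: Wittig reaction of a non-stabilised ylide under lithium-free conditions passes through the kinetically favoured cis-oxaphosphetane and should give the (Z)-alkene, the ortho-disubstituted aldehyde reinforcing this preference; any (E)-isomer is removed by chromatography.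

Step 6
Reactants: 12 5-bromobenzene-1,2,3-triol
Product: 13 1,2,3-tris(benzyloxy)-5-bromobenzene
Conditions: BnBr (3.3 equiv), K2CO3 (4 equiv), DMF, N2, rt
Reagents that add atoms: benzyl bromide, BrCc1ccccc1
Why: Threefold Williamson ether synthesis on the pyrogallol under nitrogen; the aryl bromide is inert.

Step 7
Reactants: 11 (Z)-1-[2,4-bis(benzyloxy)-6-(methoxymethoxy)phenyl]-3-[2,4,6-tris(benzyloxy)phenyl]prop-1-ene; 13 1,2,3-tris(benzyloxy)-5-bromobenzene
Product: 15 (1R,2S)-1-[2,4-bis(benzyloxy)-6-(methoxymethoxy)phenyl]-1-[3,4,5-tris(benzyloxy)phenyl]-3-[2,4,6-tris(benzyloxy)phenyl]propan-2-ol, via pinacol boronate 14 (not isolated)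
Conditions: 13 (1.5 equiv), B2pin2 (1.5 equiv), [(4S,5S)-1,3-bis(2-isopropylphenyl)-4,5-diphenylimidazolidin-2-ylidene]CuCl (5 mol %), Pd(OAc)2 (2 mol %), RuPhos (4 mol %), NaOtBu (1.5 equiv), THF, rt; then NaOH (aq), H2O2, 0 °C
Reagents that add atoms: hydrogen peroxide, OO
Why: Cu/Pd-catalysed arylboration of an alkenylarene, in which the copper boryl adds syn with boron on Cb and copper on benzylic Ca, and stereoretentive transmetalation to the arylpalladium from 13 with reductive elimination forms the Ca–aryl bond; overall syn addition to the (Z)-alkene fixes the relative configuration, the chiral NHC on copper selects the alkene face that gives (1R,2S) (ligand antipode chosen accordingly), and oxidation of the C–B bond proceeds with retention.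

Step 8
Reactants: 15 (1R,2S)-chalcan alcohol (O8a as MOM ether); 16 3,4,5-tris(benzyloxy)benzoic acid
Product: 17 (1R,2S)-1-[2,4-bis(benzyloxy)-6-(methoxymethoxy)phenyl]-1-[3,4,5-tris(benzyloxy)phenyl]-3-[2,4,6-tris(benzyloxy)phenyl]propan-2-yl 3,4,5-tris(benzyloxy)benzoate
Conditions: 16 (1.5 equiv), EDC·HCl (2 equiv), DMAP (1 equiv), CH2Cl2, rt → 35 °C
Reagents that add atoms: none
Why: Steglich esterification of the only free hydroxyl (secondary Cb–OH) with DMAP as acyl-transfer agent; no stereocentre is involved.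

Step 9
Reactants: 17 galloylated chalcan MOM ether
Product: 18 (1R,2S)-1-[2,4-bis(benzyloxy)-6-hydroxyphenyl]-1-[3,4,5-tris(benzyloxy)phenyl]-3-[2,4,6-tris(benzyloxy)phenyl]propan-2-yl 3,4,5-tris(benzyloxy)benzoate
Conditions: ZnBr2 (1.5 equiv), n-PrSH (3 equiv), CH2Cl2, 0 °C → rt
Reagents that add atoms: none
Why: Lewis-acid-assisted cleavage of the aryl MOM acetal with thiol capture of the methoxymethyl cation, which keeps that cation away from the electron-rich rings; benzyl ethers and the ester should be inert.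

Step 10
Reactants: 18 galloylated chalcan phenol
Product: 19 (1R,2S)-1-[4,6-bis(benzyloxy)-3-formyl-2-hydroxyphenyl]-1-[3,4,5-tris(benzyloxy)phenyl]-3-[2,4,6-tris(benzyloxy)phenyl]propan-2-yl 3,4,5-tris(benzyloxy)benzoate
Conditions: MgCl2 (3 equiv), Et3N (6 equiv), (CH2O)n (10 equiv), MeCN, reflux
Reagents that add atoms: formaldehyde (as paraformaldehyde), C=O
Why: Casnati–Skattebøl ortho-formylation, in which magnesium-phenoxide-bound formaldehyde attacks only the free ortho carbon C4a (C8 is substituted and para C6 is not reached through the chelate) and a second formaldehyde acts as hydride acceptor to give the salicylaldehyde.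

Step 11
Reactants: 19 salicylaldehyde
Product: 20 (1R,2S)-1-[2,4-bis(benzyloxy)-3-bromo-5-formyl-6-hydroxyphenyl]-1-[3,4,5-tris(benzyloxy)phenyl]-3-[2,4,6-tris(benzyloxy)-3,5-dibromophenyl]propan-2-yl 3,4,5-tris(benzyloxy)benzoate
Conditions: NBS (3.1 equiv), CH2Cl2, −40 → 0 °C, dark
Reagents that add atoms: N-bromosuccinimide, O=C1CCC(=O)N1Br
Why: Electrophilic aromatic bromination at the three phloroglucinol-type CH positions (ring A C6 and both CH of ring A′), which are far more activated than the pyrogallol, galloyl and benzyl rings; the bromines block these sites against alkylation in step 15 and leave in step 16.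

Step 12
Reactants: 20 tribromo salicylaldehyde
Product: 21 (1R,2S)-1-[2,4-bis(benzyloxy)-3-bromo-6-hydroxy-5-(hydroxymethyl)phenyl]-1-[3,4,5-tris(benzyloxy)phenyl]-3-[2,4,6-tris(benzyloxy)-3,5-dibromophenyl]propan-2-yl 3,4,5-tris(benzyloxy)benzoate
Conditions: NaBH4 (1.5 equiv), THF/MeOH 5:1, −20 → 0 °C; pH 7 buffer; used directly
Reagents that add atoms: none
Why: Chemoselective hydride reduction of the aldehyde (esters and aryl bromides are inert to NaBH4 at this temperature); the cold neutral work-up avoids ionisation of the electron-rich ortho-hydroxybenzyl alcohol.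

Step 13
Reactants: 22 3,4,5-tris(benzyloxy)benzaldehyde
Product: 24 potassium (E)-trifluoro{2-[3,4,5-tris(benzyloxy)phenyl]ethenyl}borate, via alkenyl pinacol boronate 23 (not isolated)
Conditions: CH2(Bpin)2 (1.2 equiv), lithium 2,2,6,6-tetramethylpiperidide (1.2 equiv, from the amine and n-BuLi), THF, −78 °C → rt; then KHF2 (aq, 4 equiv), MeOH, rt
Reagents that add atoms: bis[(pinacolato)boryl]methane, CC1(C)OB(CB2OC(C)(C)C(C)(C)O2)OC1(C)C; potassium hydrogen difluoride, [K+].F.[F-]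
Why: Boron–Wittig olefination (addition of the lithiated geminal bis(boronate) to the aldehyde and syn-elimination of the boron oxide) should give the (E)-alkenylboronate, and exchange with KHF2 gives the crystalline trifluoroborate.

Step 14
Reactants: 24 potassium (E)-alkenyltrifluoroborate; 16 3,4,5-tris(benzyloxy)benzoic acid
Product: 25 (E)-2-[3,4,5-tris(benzyloxy)phenyl]ethenyl 3,4,5-tris(benzyloxy)benzoate
Conditions: 24 (1.5 equiv), CuBr (10 mol %), DMAP (20 mol %), 4 Å MS, O2 (1 atm), CH2Cl2, 40 °C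
Reagents that add atoms: none
Why: Chan–Lam-type oxidative C–O coupling of the alkenyltrifluoroborate with the carboxylic acid retains the alkene geometry, so the (E)-enol ester should form as a single isomer, which enolate O-acylation would not ensure.

Step 15
Reactants: 21 tribromo ortho-hydroxybenzyl alcohol; 25 (E)-enol gallate
Product: 27 (2S,3R)-5,7-bis(benzyloxy)-6-bromo-2-[3,4,5-tris(benzyloxy)phenyl]-8-{(1R,2S)-3-[2,4,6-tris(benzyloxy)-3,5-dibromophenyl]-1-[3,4,5-tris(benzyloxy)phenyl]-2-[3,4,5-tris(benzyloxy)benzoyloxy]propyl}chroman-3-yl 3,4,5-tris(benzyloxy)benzoate, via ortho-quinone methide 26 (not isolated)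
Conditions: 25 (3 equiv), (R)-TRIP [(R)-3,3′-bis(2,4,6-triisopropylphenyl)-1,1′-binaphthyl-2,2′-diyl hydrogen phosphate] (10 mol %), 5 Å MS, PhMe, 0 °C → rt; 21 added over 6 h
Reagents that add atoms: none
Why: Proposed new method: the chiral phosphoric acid ionises the benzylic C4–OH of 21 with loss of water to the ortho-quinone methide 26, which remains hydrogen-bonded to the phosphate and reacts as the electron-poor 1-oxadiene O1=C8a–C4a=C4 with the enol gallate in a concerted but asynchronous inverse-demand hetero-Diels–Alder reaction. The closest known reaction type is the Brønsted-acid-catalysed (4+2) cycloaddition of in situ ortho-quinone methides with styrenes, enamides and enol ethers; an enol ester has not been used as the two-carbon partner. Ring C is closed by intermolecular (4+2) cycloaddition, the C4–C3 bond leading and the O1–C2 bond following (in the stepwise limit a 6-endo capture of the benzylic cation by O1). C2 and C3 are set relative to each other by suprafacial addition to the (E)-alkene (2,3-trans) and in the absolute sense 2S,3R by the chiral phosphate, which shields one face of the bound quinone methide because Ca and Cb are too remote to do so; the antipode of the acid is chosen to match, and the 2R,3S adduct, a diastereomer, is removed by chromatography. The regioselectivity needed (ring B on C2, gallate on C3) follows from charge build-up at the benzylic carbon, stabilised by the para-benzyloxy group, which outweighs the weakly donating acyloxy oxygen. Chemoselectivity for cycloaddition over arene alkylation is built into 21: O8a is the only free phenol, C4a its only ortho carbon carrying the leaving group, and ring A C6 and both CH of ring A′ are blocked by bromine, while slow addition to excess 25 keeps 26 dilute.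

Step 16
Reactants: 27 tribromo heptadeca-O-benzyl cycloadduct
Product: 28 (2S,3R)-5,7-dihydroxy-2-(3,4,5-trihydroxyphenyl)-8-[(1R,2S)-2-(3,4,5-trihydroxybenzoyloxy)-1-(3,4,5-trihydroxyphenyl)-3-(2,4,6-trihydroxyphenyl)propyl]chroman-3-yl 3,4,5-trihydroxybenzoate (CNP0155034.3)
Conditions: H2 (1 atm), Pd(OH)2/C, NaOAc (4 equiv), THF/MeOH 1:1, rt; filtration under N2
Reagents that add atoms: none
Why: Catalytic hydrogenolysis should cleave all seventeen benzyl ethers and, with acetate taking up HBr, the three aryl C–Br bonds; the two gallate esters, the non-benzylic C3–O and Cb–O bonds and all four stereocentres are untouched, and the benzylic C2–O1 ether is expected to survive as in other flavan-3-ol debenzylations.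

Compound list
1 | 2,4,6-trihydroxybenzaldehyde | O=Cc1c(O)cc(O)cc1O | starting material
2 | 4,6-bis(benzyloxy)-2-hydroxybenzaldehyde | O=Cc1c(O)cc(OCc3ccccc3)cc1OCc3ccccc3 | intermediate
3 | 2,4-bis(benzyloxy)-6-(methoxymethoxy)benzaldehyde | O=Cc1c(OCOC)cc(OCc3ccccc3)cc1OCc3ccccc3 | intermediate
4 | 1,3,5-tris(benzyloxy)benzene | c1c(OCc3ccccc3)cc(OCc3ccccc3)cc1OCc3ccccc3 | starting material
5 | [2,4,6-tris(benzyloxy)phenyl]lithium | [Li]c1c(OCc3ccccc3)cc(OCc3ccccc3)cc1OCc3ccccc3 | intermediate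
6 | lithium 2-[2,4,6-tris(benzyloxy)phenyl]ethanolate | [Li+].[O-]CCc1c(OCc3ccccc3)cc(OCc3ccccc3)cc1OCc3ccccc3 | intermediate
7 | 2-[2,4,6-tris(benzyloxy)phenyl]ethyl methanesulfonate | CS(=O)(=O)OCCc1c(OCc3ccccc3)cc(OCc3ccccc3)cc1OCc3ccccc3 | intermediate
8 | 1,3,5-tris(benzyloxy)-2-(2-iodoethyl)benzene | ICCc1c(OCc3ccccc3)cc(OCc3ccccc3)cc1OCc3ccccc3 | intermediate
9 | {2-[2,4,6-tris(benzyloxy)phenyl]ethyl}triphenylphosphonium iodide | [I-].c1ccc(cc1)[P+](c1ccccc1)(c1ccccc1)CCc1c(OCc3ccccc3)cc(OCc3ccccc3)cc1OCc3ccccc3 | intermediate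
10 | {2-[2,4,6-tris(benzyloxy)phenyl]ethylidene}triphenylphosphorane | c1ccc(cc1)P(c1ccccc1)(c1ccccc1)=CCc1c(OCc3ccccc3)cc(OCc3ccccc3)cc1OCc3ccccc3 | intermediate
11 | (Z)-1-[2,4-bis(benzyloxy)-6-(methoxymethoxy)phenyl]-3-[2,4,6-tris(benzyloxy)phenyl]prop-1-ene | COCOc1cc(OCc3ccccc3)cc(OCc3ccccc3)c1/C=C\Cc1c(OCc3ccccc3)cc(OCc3ccccc3)cc1OCc3ccccc3 | intermediate
12 | 5-bromobenzene-1,2,3-triol | Oc1cc(Br)cc(O)c1O | starting material
13 | 1,2,3-tris(benzyloxy)-5-bromobenzene | Brc1cc(OCc3ccccc3)c(OCc3ccccc3)c(OCc3ccccc3)c1 | intermediate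
14 | 2-{(1R,2S)-1-[2,4-bis(benzyloxy)-6-(methoxymethoxy)phenyl]-1-[3,4,5-tris(benzyloxy)phenyl]-3-[2,4,6-tris(benzyloxy)phenyl]propan-2-yl}-4,4,5,5-tetramethyl-1,3,2-dioxaborolane | CC1(C)OB(OC1(C)C)[C@@H](Cc1c(OCc3ccccc3)cc(OCc3ccccc3)cc1OCc3ccccc3)[C@H](c1cc(OCc3ccccc3)c(OCc3ccccc3)c(OCc3ccccc3)c1)c1c(OCc3ccccc3)cc(OCc3ccccc3)cc1OCOC | intermediate
15 | (1R,2S)-1-[2,4-bis(benzyloxy)-6-(methoxymethoxy)phenyl]-1-[3,4,5-tris(benzyloxy)phenyl]-3-[2,4,6-tris(benzyloxy)phenyl]propan-2-ol | O[C@@H](Cc1c(OCc3ccccc3)cc(OCc3ccccc3)cc1OCc3ccccc3)[C@H](c1cc(OCc3ccccc3)c(OCc3ccccc3)c(OCc3ccccc3)c1)c1c(OCc3ccccc3)cc(OCc3ccccc3)cc1OCOC | intermediate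
16 | 3,4,5-tris(benzyloxy)benzoic acid | OC(=O)c1cc(OCc3ccccc3)c(OCc3ccccc3)c(OCc3ccccc3)c1 | starting material
17 | (1R,2S)-1-[2,4-bis(benzyloxy)-6-(methoxymethoxy)phenyl]-1-[3,4,5-tris(benzyloxy)phenyl]-3-[2,4,6-tris(benzyloxy)phenyl]propan-2-yl 3,4,5-tris(benzyloxy)benzoate | O=C(O[C@@H](Cc1c(OCc3ccccc3)cc(OCc3ccccc3)cc1OCc3ccccc3)[C@H](c1cc(OCc3ccccc3)c(OCc3ccccc3)c(OCc3ccccc3)c1)c1c(OCc3ccccc3)cc(OCc3ccccc3)cc1OCOC)c1cc(OCc3ccccc3)c(OCc3ccccc3)c(OCc3ccccc3)c1 | intermediate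
18 | (1R,2S)-1-[2,4-bis(benzyloxy)-6-hydroxyphenyl]-1-[3,4,5-tris(benzyloxy)phenyl]-3-[2,4,6-tris(benzyloxy)phenyl]propan-2-yl 3,4,5-tris(benzyloxy)benzoate | O=C(O[C@@H](Cc1c(OCc3ccccc3)cc(OCc3ccccc3)cc1OCc3ccccc3)[C@H](c1cc(OCc3ccccc3)c(OCc3ccccc3)c(OCc3ccccc3)c1)c1c(OCc3ccccc3)cc(OCc3ccccc3)cc1O)c1cc(OCc3ccccc3)c(OCc3ccccc3)c(OCc3ccccc3)c1 | intermediate
19 | (1R,2S)-1-[4,6-bis(benzyloxy)-3-formyl-2-hydroxyphenyl]-1-[3,4,5-tris(benzyloxy)phenyl]-3-[2,4,6-tris(benzyloxy)phenyl]propan-2-yl 3,4,5-tris(benzyloxy)benzoate | O=C(O[C@@H](Cc1c(OCc3ccccc3)cc(OCc3ccccc3)cc1OCc3ccccc3)[C@H](c1cc(OCc3ccccc3)c(OCc3ccccc3)c(OCc3ccccc3)c1)c1c(OCc3ccccc3)cc(OCc3ccccc3)c(C=O)c1O)c1cc(OCc3ccccc3)c(OCc3ccccc3)c(OCc3ccccc3)c1 | intermediate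
20 | (1R,2S)-1-[2,4-bis(benzyloxy)-3-bromo-5-formyl-6-hydroxyphenyl]-1-[3,4,5-tris(benzyloxy)phenyl]-3-[2,4,6-tris(benzyloxy)-3,5-dibromophenyl]propan-2-yl 3,4,5-tris(benzyloxy)benzoate | O=C(O[C@@H](Cc1c(OCc3ccccc3)c(Br)c(OCc3ccccc3)c(Br)c1OCc3ccccc3)[C@H](c1cc(OCc3ccccc3)c(OCc3ccccc3)c(OCc3ccccc3)c1)c1c(OCc3ccccc3)c(Br)c(OCc3ccccc3)c(C=O)c1O)c1cc(OCc3ccccc3)c(OCc3ccccc3)c(OCc3ccccc3)c1 | intermediate
21 | (1R,2S)-1-[2,4-bis(benzyloxy)-3-bromo-6-hydroxy-5-(hydroxymethyl)phenyl]-1-[3,4,5-tris(benzyloxy)phenyl]-3-[2,4,6-tris(benzyloxy)-3,5-dibromophenyl]propan-2-yl 3,4,5-tris(benzyloxy)benzoate | O=C(O[C@@H](Cc1c(OCc3ccccc3)c(Br)c(OCc3ccccc3)c(Br)c1OCc3ccccc3)[C@H](c1cc(OCc3ccccc3)c(OCc3ccccc3)c(OCc3ccccc3)c1)c1c(OCc3ccccc3)c(Br)c(OCc3ccccc3)c(CO)c1O)c1cc(OCc3ccccc3)c(OCc3ccccc3)c(OCc3ccccc3)c1 | intermediate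
22 | 3,4,5-tris(benzyloxy)benzaldehyde | O=Cc1cc(OCc3ccccc3)c(OCc3ccccc3)c(OCc3ccccc3)c1 | starting material
23 | (E)-4,4,5,5-tetramethyl-2-{2-[3,4,5-tris(benzyloxy)phenyl]ethenyl}-1,3,2-dioxaborolane | CC1(C)OB(OC1(C)C)/C=C/c1cc(OCc3ccccc3)c(OCc3ccccc3)c(OCc3ccccc3)c1 | intermediate
24 | potassium (E)-trifluoro{2-[3,4,5-tris(benzyloxy)phenyl]ethenyl}borate | [K+].F[B-](F)(F)/C=C/c1cc(OCc3ccccc3)c(OCc3ccccc3)c(OCc3ccccc3)c1 | intermediate
25 | (E)-2-[3,4,5-tris(benzyloxy)phenyl]ethenyl 3,4,5-tris(benzyloxy)benzoate | O=C(O/C=C/c1cc(OCc3ccccc3)c(OCc3ccccc3)c(OCc3ccccc3)c1)c1cc(OCc3ccccc3)c(OCc3ccccc3)c(OCc3ccccc3)c1 | intermediate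
26 | ortho-quinone methide of 21 (6-methylidene-cyclohexa-2,4-dienone of ring A; Ca 1R, Cb 2S) | O=C(O[C@@H](Cc1c(OCc3ccccc3)c(Br)c(OCc3ccccc3)c(Br)c1OCc3ccccc3)[C@H](c1cc(OCc3ccccc3)c(OCc3ccccc3)c(OCc3ccccc3)c1)C1=C(OCc3ccccc3)C(Br)=C(OCc3ccccc3)C(=C)C1=O)c1cc(OCc3ccccc3)c(OCc3ccccc3)c(OCc3ccccc3)c1 | intermediate
27 | (2S,3R)-5,7-bis(benzyloxy)-6-bromo-2-[3,4,5-tris(benzyloxy)phenyl]-8-{(1R,2S)-3-[2,4,6-tris(benzyloxy)-3,5-dibromophenyl]-1-[3,4,5-tris(benzyloxy)phenyl]-2-[3,4,5-tris(benzyloxy)benzoyloxy]propyl}chroman-3-yl 3,4,5-tris(benzyloxy)benzoate | O=C(O[C@@H](Cc1c(OCc3ccccc3)c(Br)c(OCc3ccccc3)c(Br)c1OCc3ccccc3)[C@H](c1cc(OCc3ccccc3)c(OCc3ccccc3)c(OCc3ccccc3)c1)c1c(OCc3ccccc3)c(Br)c(OCc3ccccc3)c2c1O[C@@H](c1cc(OCc3ccccc3)c(OCc3ccccc3)c(OCc3ccccc3)c1)[C@H](OC(=O)c1cc(OCc3ccccc3)c(OCc3ccccc3)c(OCc3ccccc3)c1)C2)c1cc(OCc3ccccc3)c(OCc3ccccc3)c(OCc3ccccc3)c1 | intermediate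
28 | (2S,3R)-5,7-dihydroxy-2-(3,4,5-trihydroxyphenyl)-8-[(1R,2S)-2-(3,4,5-trihydroxybenzoyloxy)-1-(3,4,5-trihydroxyphenyl)-3-(2,4,6-trihydroxyphenyl)propyl]chroman-3-yl 3,4,5-trihydroxybenzoate (CNP0155034.3) | O=C(O[C@@H](Cc1c(O)cc(O)cc1O)[C@H](c1cc(O)c(O)c(O)c1)c1c(O)cc(O)c2c1O[C@@H](c1cc(O)c(O)c(O)c1)[C@H](OC(=O)c1cc(O)c(O)c(O)c1)C2)c1cc(O)c(O)c(O)c1 | target

Total step count: 16. Longest linear sequence: 11 steps (4 → 7 → 9 → 11 → 15 → 17 → 18 → 19 → 20 → 21 → 27 → 28).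

Steps most likely to fail

1. Step 15 (labelled step). The quinone methide may be consumed by stepwise cationic paths: addition in the opposite orientation to give the 3-aryl-2-acyloxy isomer, acyl transfer from the enol ester, or self-condensation. It may also add with poor facial discrimination. The fallback uses known chemistry and runs from 20 back to 27. Petasis-type condensation of salicylaldehyde 20 with trifluoroborate 24 and Bn2NH (20 mol %) in DMF at 80 °C should give the flav-3-ene F1 by alkenyl transfer to the iminium, loss of the amine and 6π-oxa-electrocyclisation. Both C2 epimers are expected, and they are separated here or after the next operation. Hydroboration with BH3·SMe2 anti to the C2 aryl group and oxidation with NaBO3·4H2O should give the 2,3-trans-flavan-3-ol F2. Steglich esterification of F2 with 16 (EDC·HCl, DMAP) gives 27.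

2. Step 7. Borylcupration of the hindered, electron-rich (Z)-alkene may be slow, the syn pathway may leak at the benzylic copper stage, or enantiofacial control may be insufficient. The fallback runs from 3 back to 15 with a 4-phenyloxazolidinone auxiliary.
   - Horner–Wadsworth–Emmons reaction of 3 with diethyl {2-oxo-2-[(4S)-2-oxo-4-phenyl-1,3-oxazolidin-3-yl]ethyl}phosphonate (LiCl, iPr2NEt, MeCN) gives the (E)-enoyl imide F3.
   - The aryl Grignard reagent F4, made from 13 and magnesium, adds with CuBr·SMe2 to the chelated s-cis imide anti to the 4-phenyl group and gives the conjugate adduct F5 with Ca (R).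
   - The dibutylboron (Z)-enolate of F5 (Bu2BOTf, iPr2NEt) is brominated by NBS anti to the auxiliary to give the (2S)-bromo imide F6.
   - LiBH4 in THF/H2O removes the auxiliary and gives the bromohydrin F7.
   - K2CO3 in MeOH closes the terminal epoxide F8 with inversion at Cb, which sets the required Ca/Cb relationship.
   - Aryllithium 5 with BF3·OEt2 at −78 °C opens F8 at its CH2 terminus to give 15.

3. Step 12. The electron-rich ortho-hydroxybenzyl alcohol may ionise during reduction or isolation, leading to over-reduction to the C4a-methyl compound or to self-condensation. The fallback runs from 18 back to 21 and bypasses 19 and 20. Boron-templated ortho-hydroxymethylation of 18 with phenylboronic acid, paraformaldehyde and catalytic propanoic acid in toluene at 90 °C with removal of water should give the cyclic phenylboronate F9, a storable masked form of the benzyl alcohol. NBS (3.1 equiv) as in step 11 gives the tribromo cyclic boronate F10. Exchange with 2,2-dimethylpropane-1,3-diol in CH2Cl2/MeOH at rt releases 21 just before step 15.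

Further compounds
F1 | step 15 | (1R,2S)-1-{(2R)-5,7-bis(benzyloxy)-6-bromo-2-[3,4,5-tris(benzyloxy)phenyl]-2H-chromen-8-yl}-1-[3,4,5-tris(benzyloxy)phenyl]-3-[2,4,6-tris(benzyloxy)-3,5-dibromophenyl]propan-2-yl 3,4,5-tris(benzyloxy)benzoate | O=C(O[C@@H](Cc1c(OCc3ccccc3)c(Br)c(OCc3ccccc3)c(Br)c1OCc3ccccc3)[C@H](c1cc(OCc3ccccc3)c(OCc3ccccc3)c(OCc3ccccc3)c1)c1c(OCc3ccccc3)c(Br)c(OCc3ccccc3)c2c1O[C@@H](c1cc(OCc3ccccc3)c(OCc3ccccc3)c(OCc3ccccc3)c1)C=C2)c1cc(OCc3ccccc3)c(OCc3ccccc3)c(OCc3ccccc3)c1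
F2 | step 15 | (1R,2S)-1-{(2S,3R)-5,7-bis(benzyloxy)-6-bromo-3-hydroxy-2-[3,4,5-tris(benzyloxy)phenyl]chroman-8-yl}-1-[3,4,5-tris(benzyloxy)phenyl]-3-[2,4,6-tris(benzyloxy)-3,5-dibromophenyl]propan-2-yl 3,4,5-tris(benzyloxy)benzoate | O=C(O[C@@H](Cc1c(OCc3ccccc3)c(Br)c(OCc3ccccc3)c(Br)c1OCc3ccccc3)[C@H](c1cc(OCc3ccccc3)c(OCc3ccccc3)c(OCc3ccccc3)c1)c1c(OCc3ccccc3)c(Br)c(OCc3ccccc3)c2c1O[C@@H](c1cc(OCc3ccccc3)c(OCc3ccccc3)c(OCc3ccccc3)c1)[C@H](O)C2)c1cc(OCc3ccccc3)c(OCc3ccccc3)c(OCc3ccccc3)c1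
F3 | step 7 | (4S)-3-{(2E)-3-[2,4-bis(benzyloxy)-6-(methoxymethoxy)phenyl]prop-2-enoyl}-4-phenyl-1,3-oxazolidin-2-one | O=C1OC[C@H](c2ccccc2)N1C(=O)/C=C/c1c(OCOC)cc(OCc3ccccc3)cc1OCc3ccccc3
F4 | step 7 | [3,4,5-tris(benzyloxy)phenyl]magnesium bromide | Br[Mg]c1cc(OCc3ccccc3)c(OCc3ccccc3)c(OCc3ccccc3)c1
F5 | step 7 | (4S)-3-{(3R)-3-[2,4-bis(benzyloxy)-6-(methoxymethoxy)phenyl]-3-[3,4,5-tris(benzyloxy)phenyl]propanoyl}-4-phenyl-1,3-oxazolidin-2-one | O=C1OC[C@H](c2ccccc2)N1C(=O)C[C@H](c1cc(OCc3ccccc3)c(OCc3ccccc3)c(OCc3ccccc3)c1)c1c(OCc3ccccc3)cc(OCc3ccccc3)cc1OCOC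
F6 | step 7 | (4S)-3-{(2S,3R)-3-[2,4-bis(benzyloxy)-6-(methoxymethoxy)phenyl]-2-bromo-3-[3,4,5-tris(benzyloxy)phenyl]propanoyl}-4-phenyl-1,3-oxazolidin-2-one | O=C1OC[C@H](c2ccccc2)N1C(=O)[C@@H](Br)[C@H](c1cc(OCc3ccccc3)c(OCc3ccccc3)c(OCc3ccccc3)c1)c1c(OCc3ccccc3)cc(OCc3ccccc3)cc1OCOC
F7 | step 7 | (2S,3R)-3-[2,4-bis(benzyloxy)-6-(methoxymethoxy)phenyl]-2-bromo-3-[3,4,5-tris(benzyloxy)phenyl]propan-1-ol | OC[C@@H](Br)[C@H](c1cc(OCc3ccccc3)c(OCc3ccccc3)c(OCc3ccccc3)c1)c1c(OCc3ccccc3)cc(OCc3ccccc3)cc1OCOC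
F8 | step 7 | (2R)-2-{(R)-[2,4-bis(benzyloxy)-6-(methoxymethoxy)phenyl][3,4,5-tris(benzyloxy)phenyl]methyl}oxirane | C1O[C@@H]1[C@H](c1cc(OCc3ccccc3)c(OCc3ccccc3)c(OCc3ccccc3)c1)c1c(OCc3ccccc3)cc(OCc3ccccc3)cc1OCOC
F9 | step 12 | (1R,2S)-1-[5,7-bis(benzyloxy)-2-phenyl-4H-1,3,2-benzodioxaborinin-8-yl]-1-[3,4,5-tris(benzyloxy)phenyl]-3-[2,4,6-tris(benzyloxy)phenyl]propan-2-yl 3,4,5-tris(benzyloxy)benzoate | O=C(O[C@@H](Cc1c(OCc3ccccc3)cc(OCc3ccccc3)cc1OCc3ccccc3)[C@H](c1cc(OCc3ccccc3)c(OCc3ccccc3)c(OCc3ccccc3)c1)c1c(OCc3ccccc3)cc(OCc3ccccc3)c2c1OB(c1ccccc1)OC2)c1cc(OCc3ccccc3)c(OCc3ccccc3)c(OCc3ccccc3)c1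
F10 | step 12 | (1R,2S)-1-[5,7-bis(benzyloxy)-6-bromo-2-phenyl-4H-1,3,2-benzodioxaborinin-8-yl]-1-[3,4,5-tris(benzyloxy)phenyl]-3-[2,4,6-tris(benzyloxy)-3,5-dibromophenyl]propan-2-yl 3,4,5-tris(benzyloxy)benzoate | O=C(O[C@@H](Cc1c(OCc3ccccc3)c(Br)c(OCc3ccccc3)c(Br)c1OCc3ccccc3)[C@H](c1cc(OCc3ccccc3)c(OCc3ccccc3)c(OCc3ccccc3)c1)c1c(OCc3ccccc3)c(Br)c(OCc3ccccc3)c2c1OB(c1ccccc1)OC2)c1cc(OCc3ccccc3)c(OCc3ccccc3)c(OCc3ccccc3)c1
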